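# Total synthesis proposal for michaolide A (34)

## The problem

Michaolide A (34) is a cembranolide. Ring A is a 14-membered carbocycle (C1–C14, methyl groups on C4, C8 and C12). It is trans-fused at C1–C2 to an α-methylene-γ-butyrolactone (ring B: C1, C2, O, C16, C15, exocyclic C17) and carries a trans, trisubstituted epoxide at C3–C4 (ring C).

Ring A has no heteroatom, so its closure must be a C–C bond formation against the entropy of a fourteen-carbon chain. Its two alkenes (C7=C8, C11=C12) are E and trisubstituted, a pattern that olefin metathesis does not deliver reliably in a ring of this size.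

Six of the seven stereocentres are contiguous (14R, 1R, 2S, 3S, 4S, 5R). The seventh, C9 (S), lies four bonds from C5 and five from C14, beyond any neighbouring-group control, so it must be tied to the block by one reagent or be set alone.

Inside the block C2 is the hub. O14 and O2 are 1,3-anti, and C15 on C1 is anti to O14 and syn to O2. These are the relations of an erythro epoxy alcohol (C2 carbinol, trans C1–C14 epoxide) opened at C1 with inversion. In contrast, C4–O and C5–O are threo, which a C5-hydroxyl-directed epoxidation would not give, so C5 has to be set after ring C.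

Three secondary oxygens must be told apart: acetates at C5 and C14, a free hydroxyl at C9.

Several groups forbid strong base, hydride, soft nucleophiles and strong acid late in the route:
- the acrylate of ring B, a Michael acceptor;
- ring C, flanked by two C–O bonds;
- the acetates;
- the 3-hydroxy-1,5-diene C7=C8–C9(OH)–C10–C11=C12, an anionic oxy-Cope substrate.

The feature that makes the key step possible is the segment C5(O)–C6H2–C7H=C8(CH3)–C9(O) of ring A. It is an (E)-2-methylpent-2-ene-1,5-diol with 1,5-anti configuration. Its two carbinol carbons are former aldehyde carbons, and its three inner carbons plus the methyl group equal one allene-derived bis-boron unit.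

## Retrosynthesis

**34 ⇒ 31 (no C–C bond cut).** The C5 acetate is removed, which leads through 33 and 32 to the macrocyclic 5,9-diol 31. The C14 acetate stays, because it serves as the protecting group of O14 from step 11 on. The forward reactions must tell the allylic C9 hydroxyl (next to an sp2 carbon) from the C5 hydroxyl (next to the quaternary C4). Silylation of C9, acetylation of C5 and desilylation do this.

**31 ⇒ 21 + 24 (+ 26): cut C5–C6 and C8–C9 together.**
- Cutting only C8–C9 (alkenyl metal plus aldehyde) or only C5–C6 would leave a bifunctional chain in which C5 or C9 and the E-alkene must be made beforehand, each by its own operation.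
- Cutting both releases a three-carbon linchpin (C6–C8 with its methyl group, allenylboronate 24) and the dialdehyde 21.
- 21 has no ring A, no C7=C8, no C5 and no C9 stereocentre, and its two ends come from one double oxidation.
- The forward reaction must form two C–C bonds, the ring, one E-alkene and two stereocentres related 1,5-anti by one chiral borane (26), and it must distinguish the two aldehydes.

**21 ⇒ 20 ⇒ 19: remove two oxidation levels and the oxygen of ring C.** The C5 hydroxyl of 19 is a primary (E)-allylic alcohol of the best substrate class for the Sharpless epoxidation, so C3 and C4 are set by the tartrate and not by C2. Directed delivery from C2 would have to fight the allylic strain of the C4 methyl group. The precursor 19 has three stereocentres. Epoxidation must leave the electron-poor C15=C17 and the homoallylic C11=C12 alone.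

**19 ⇐ 18 ⇐ 17 ⇒ 15: cut C1–C15 and C15=C17.**
- Cutting C1–C2 or C1–C14 instead (allylmetal plus aldehyde) would leave the C14/C1 relation to a transition state whose natural sense is the wrong one for this triad.
- Cutting C1–C15 turns ring B into a phosphonoacetate ester on O2 and turns C1/C14 into a trans epoxide.
- The tether then decides the regiochemistry (C1, not C14) and the SN2 course decides the configuration.
- The forward cascade must open the epoxide, free O14 and install C17.

**15 ⇒ 14 ⇒ 13: remove the ester and the epoxide oxygen.** 13 is a bis-allylic alcohol with a single stereocentre, C2. For the (S)-carbinol, D-(−)-tartrate is matched for C1=C14 and mismatched for C3=C4. One catalyst therefore has to pick the alkene and the face, which sets C14 and, provisionally, C1.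

**13 ⇒ 5 + 10: cut C1–C2.** This is the only bond whose scission gives two achiral fragments of similar size: enyne 5 (C9–C14, C1) and enal 10 (C2–C5). Cutting C2–C3 instead would need a skipped dienal that isomerises into conjugation. The forward reaction is a catalytic asymmetric alkenylzinc addition.

**Fragments.**
- 5 ⇒ 4 ⇒ 3 ⇒ 2 ⇒ 1: the C13–C14 bond comes from an acetylide, and O13 from allylic oxidation of a prenyl-type terminus that already has the right alkene.
- 10 ⇒ 9 ⇒ 6: C4–CH3 and C2–C3 come from carboalumination and hydroxymethylation.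
- 24 ⇒ 23 ⇒ 22: the C–B bond comes from SN2′ borylation.
- 26 ⇒ 25.

## Roads not taken

**Alternative 1:** the most obvious cut is C1–C2 together with the C16–O bond of ring B.
- Forward step: intramolecular Nozaki–Hiyama–Kishi-type (CrCl2, divalent chromium) or zinc Barbier 2-(alkoxycarbonyl)allylation of the bromo enoate aldehyde A1, then lactonisation to 33.
- A1 must already hold C3, C4, C5, C9 and C14 and both E-alkenes, each made by its own operation. The closure adds only C1 and C2, and C9 remains unrelated to the block.
- The allylmetal equilibrates between its geometries, so the trans fusion rests on the macrocyclic transition state alone.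
- In the conformer of least allylic strain the aldehyde would have to approach C1 on the side of O14, which is the hindered side.
- The chosen plan sets C1 by an SN2 reaction and spends the ring closure on the two stereocentres that are hardest to relate.

**Alternative 2:** cut C7=C8 as an alkyne.
- Forward step: ring-closing alkyne metathesis of the diyne A2 with Mo(≡CC6H4OMe)(OSiPh3)3 to the cycloalkyne A3. Hydroxyl-directed trans-hydrostannation ([Cp*RuCl]4, Bu3SnH) and methyl cross-coupling then lead to 34.
- The alkene geometry would be secure.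
- However, the closure creates no stereocentre. C5 and C9 need two separate asymmetric additions before it.
- Two organometallic steps with stoichiometric tin follow it, in the presence of the acrylate of ring B.
- The plan costs more steps on both sides of the ring closure.

**Alternative 3:** cut the C9–O bond.
- Forward step: late allylic hydroxylation of 9-deoxymichaolide A (A4) by an engineered cytochrome P450 monooxygenase.
- This would remove the remote stereocentre and all protecting groups at C9.
- A4 offers four allylic CH2 groups (C6, C9, C10, C13) and two allylic methyl groups of similar strength, plus two epoxidisable alkenes. A selective variant would therefore have to be evolved for this substrate.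
- Ring A, C5 and the E-alkene C7=C8 would still have to be made by other means.
- The chosen key step solves these problems and C9 in one operation.

Key step: step 18

Assumption: atom labels C1–C17 are those of the cembrane skeleton of 34 and are used for all intermediates, whose CIP letters may change through priority only. The sense of induction of (−)-MIB and of the Ipc groups is taken from the accepted models; should one run the other way, the enantiomeric ligand or pinene is used.

## Steps

Step 1
Reactants: 1 4-methylpent-3-en-1-ol
Product: 2 tert-butyl(dimethyl)[(4-methylpent-3-en-1-yl)oxy]silane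
Conditions: TBSCl, imidazole, CH2Cl2, 0 °C to rt
Reagents that add atoms: tert-butyldimethylsilyl chloride, CC(C)(C)[Si](C)(C)Cl
Why: Standard silylation of a primary alcohol; the ether masks O9 until step 12.

Step 2
Reactants: 2 tert-butyl(dimethyl)[(4-methylpent-3-en-1-yl)oxy]silane
Product: 3 (E)-5-(tert-butyldimethylsilyloxy)-2-methylpent-2-en-1-ol
Conditions: SeO2 (cat.), t-BuOOH, salicylic acid (cat.), CH2Cl2, rt
Reagents that add atoms: tert-butyl hydroperoxide, CC(C)(C)OO
Why: Riley-type allylic oxidation (ene reaction, then [2,3]-shift) attacks the methyl group trans to the chain of a prenyl terminus, so the C11=C12 alkene should emerge E with O on C13.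

Step 3
Reactants: 3 (E)-5-(tert-butyldimethylsilyloxy)-2-methylpent-2-en-1-ol
Product: 4 (E)-[(5-bromo-4-methylpent-3-en-1-yl)oxy](tert-butyl)dimethylsilane
Conditions: CBr4, PPh3, CH2Cl2, 0 °C
Reagents that add atoms: carbon tetrabromide, BrC(Br)(Br)Br
Why: Appel reaction under neutral conditions; primary allylic alcohols react by SN2 without transposition, and the silyl ether is inert.

Step 4
Reactants: 4 (E)-[(5-bromo-4-methylpent-3-en-1-yl)oxy](tert-butyl)dimethylsilane
Product: 5 (E)-tert-butyl(dimethyl)[(4-methylhept-3-en-6-yn-1-yl)oxy]silane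
Conditions: HC≡CMgBr (excess), CuBr·SMe2 (10 mol %), THF, 0 °C to rt
Reagents that add atoms: ethynylmagnesium bromide, C#C[Mg]Br
Why: Coupling of an alkynyl Grignard reagent with a primary allylic bromide under catalysis by monovalent copper gives the skipped enyne at the unsubstituted terminus (C13–C14 bond); the alkene is not touched.

Step 5
Reactants: 6 tert-butyl(dimethyl)(prop-2-yn-1-yloxy)silane
Product: 9 (E)-4-(tert-butyldimethylsilyloxy)-3-methylbut-2-en-1-ol, via alkenylalane 7 (not isolated), via lithium alanate 8 (not isolated)
Conditions: Me3Al, Cp2ZrCl2 (25 mol %), CH2Cl2, 0 °C to rt; n-BuLi, THF/hexane, −78 °C; (CH2O)n, rt; aq. work-up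
Reagents that add atoms: trimethylaluminium, C[Al](C)C; formaldehyde (as paraformaldehyde), C=O
Why: Zirconium-catalysed carboalumination adds CH3 and Al syn with Al at the terminus, and the ate complex is hydroxymethylated with retention, so C2 ends cis to the C4 methyl group (E alkene C3=C4).

Step 6
Reactants: 9 (E)-4-(tert-butyldimethylsilyloxy)-3-methylbut-2-en-1-ol
Product: 10 (E)-4-(tert-butyldimethylsilyloxy)-3-methylbut-2-enal
Conditions: MnO2, CH2Cl2, rt
Reagents that add atoms: none
Why: Allylic oxidation with MnO2 stops at the enal and keeps the alkene geometry.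

Step 7
Reactants: 5 (E)-tert-butyl(dimethyl)[(4-methylhept-3-en-6-yn-1-yl)oxy]silane; 10 (E)-4-(tert-butyldimethylsilyloxy)-3-methylbut-2-enal
Product: 13 (2E,4S,5E,8E)-1,11-bis(tert-butyldimethylsilyloxy)-2,8-dimethylundeca-2,5,8-trien-4-ol (C2 carbinol), via alkenylborane 11 (not isolated), via alkenylzinc 12 (not isolated)
Conditions: Cy2BH (made in the flask from cyclohexene and BH3·SMe2), toluene, 0 °C to rt; Me2Zn, −78 °C; (−)-MIB [(2S)-3-exo-morpholinoisoborneol, 5 mol %], then 10, −30 to 0 °C; aq. work-up
Reagents that add atoms: none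
Why: Cy2BH hydroborates the terminal alkyne only (E-alkenylborane), boron-to-zinc exchange gives 12, and the amino-alcohol-catalysed asymmetric alkenylzinc addition delivers the alkenyl group to the Si face of the enal, which forms C1–C2 and sets C2 (S).

Step 8
Reactants: 13 (2E,4S,5E,8E)-1,11-bis(tert-butyldimethylsilyloxy)-2,8-dimethylundeca-2,5,8-trien-4-ol
Product: 14 the (4R,5R,6R)-5,6-epoxide of 13 (trans epoxide C1–C14, erythro to the C2 carbinol; C1 R, C2 R, C14 R)
Conditions: Ti(OiPr)4 (15 mol %), D-(−)-DIPT (20 mol %), t-BuOOH (1.2 equiv), 4 Å MS, CH2Cl2, −20 °C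
Reagents that add atoms: tert-butyl hydroperoxide, CC(C)(C)OO
Why: Sharpless epoxidation in its kinetic-resolution mode: for the (S)-carbinol the E-disubstituted C1=C14 alkene is the matched, fast partner of D-(−)-tartrate and gives the erythro epoxide (sets C14 and the provisional C1), whereas C3=C4 is mismatched and burdened by its cis methyl group, and the minor enantiomer of 13 reacts slowly, which should raise the optical purity.

Step 9
Reactants: 14 epoxy alcohol
Product: 15 the 2-(diethoxyphosphoryl)acetate of 14 (ester on O2)
Conditions: (EtO)2P(O)CH2CO2H, DCC, DMAP (cat.), CH2Cl2, 0 °C to rt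
Reagents that add atoms: 2-(diethoxyphosphoryl)acetic acid, OC(=O)CP(=O)(OCC)OCC
Why: Steglich esterification of a secondary alcohol under neutral conditions, which spare the epoxide and the allylic C–O bond; it brings in C15 and C16.

Step 10
Reactants: 15 phosphonoacetate of 14
Product: 17 (1R,2R,14R)-α-methylene-γ-butyrolactone alcohol: ring B with the (E)-3-(silyloxy)-2-methylprop-1-enyl group on C2 and, trans to it on C1, the C14 carbinol chain, via phosphono lactone 16 (not isolated)
Conditions: KOtBu (1.05 equiv), THF, 0 to 40 °C; then (CH2O)n, rt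
Reagents that add atoms: formaldehyde (as paraformaldehyde), C=O
Why: Proposed new method: the phosphonoacetate carbanion at C15, tethered through O2, can reach only the backside of the proximal epoxide carbon C1 in a 5-(enolexo)-exo-tet closure (the exocyclic P=O keeps the anion stabilised while the ring forms), which closes ring B with inversion at C1 and frees O14 with retention at C14; the alkoxide then takes the acidic C15 proton, which regenerates the phosphonate carbanion of 16 and keeps the alkoxide from attacking phosphorus (the cyclopropanation channel), and a Horner–Wadsworth–Emmons reaction with formaldehyde installs C17. The closest known reaction types are the telescoped intramolecular Michael addition/olefination of phosphonoacetates of γ-hydroxy enones, the base-induced 5-exo opening of 2,3-epoxy alcohol carbamates at the proximal carbon, and the intermolecular opening of epoxides by phosphonoacetate anions.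

Step 11
Reactants: 17 α-methylene lactone alcohol
Product: 18 the C14 acetate of 17
Conditions: Ac2O, pyridine, DMAP (cat.), CH2Cl2, 0 °C
Reagents that add atoms: acetic anhydride, CC(=O)OC(C)=O
Why: Acetylation of the only free hydroxyl group installs the first acetate of the target, which also blocks translactonisation to O14.

Step 12
Reactants: 18 C14 acetate
Product: 19 (1R,2R,14R)-diol with free primary hydroxyl groups at C5 and C9
Conditions: HF·pyridine, pyridine, THF, 0 °C to rt
Reagents that add atoms: none
Why: Buffered HF cleaves both primary TBS ethers at once without base, so the acetate, the lactone and the acrylate should survive.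

Step 13
Reactants: 19 diol
Product: 20 (1R,2S,3S,4S,14R)-epoxy diol (ring C in place)
Conditions: Ti(OiPr)4 (20 mol %), L-(+)-DET (25 mol %), t-BuOOH, 4 Å MS, CH2Cl2, −20 °C
Reagents that add atoms: tert-butyl hydroperoxide, CC(C)(C)OO
Why: Sharpless epoxidation of a primary (E)-2-methylallylic alcohol; L-(+)-tartrate sets 3S,4S by reagent control, and the homoallylic C11=C12 and the electron-poor C15=C17 alkenes react far more slowly.

Step 14
Reactants: 20 epoxy diol
Product: 21 (1R,2S,3S,4R,14R)-dialdehyde (C5 epoxy aldehyde and C9 β,γ-unsaturated aldehyde; same spatial arrangement as 20)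
Conditions: Dess–Martin periodinane (2.4 equiv), NaHCO3, CH2Cl2, 0 °C; used at once
Reagents that add atoms: none
Why: Dess–Martin oxidation of both primary alcohols under buffered, amine-free conditions, which should avoid migration of C11=C12 into conjugation; C4 has no hydrogen, so the epoxy aldehyde cannot epimerise.

Step 15
Reactants: 22 but-2-yn-1-ol
Product: 23 but-2-yn-1-yl methyl carbonate
Conditions: ClCO2Me, pyridine, CH2Cl2, 0 °C
Reagents that add atoms: methyl chloroformate, COC(=O)Cl
Why: Routine acylation; the carbonate is the leaving group for step 16.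

Step 16
Reactants: 23 but-2-yn-1-yl methyl carbonate
Product: 24 2-(buta-2,3-dien-2-yl)-4,4,5,5-tetramethyl-1,3,2-dioxaborolane
Conditions: B2pin2, CuCl (5 mol %), Xantphos (5 mol %), KOtBu (10 mol %), THF, rt
Reagents that add atoms: bis(pinacolato)diboron, CC1(C)OB(OC1(C)C)B1OC(C)(C)C(C)(C)O1
Why: γ-Selective (SN2′) borylation of a propargylic carbonate under catalysis by monovalent copper places boron on the methyl-bearing alkyne carbon and gives the allenylboronate.

Step 17
Reactants: 25 (1S,5S)-(−)-α-pinene
Product: 26 (+)-diisopinocampheylborane, (lIpc)2BH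
Conditions: BH3·SMe2, THF, 0 °C; crystallisation
Reagents that add atoms: borane–dimethyl sulfide, C[S+](C)[BH3-]
Why: Double hydroboration of α-pinene from the face opposite the gem-dimethyl bridge; crystallisation of the dialkylborane upgrades its optical purity.

Step 18
Reactants: 24 allenylboronate; 26 (lIpc)2BH; 21 dialdehyde
Product: 31 5-O-deacetylmichaolide A (macrocyclic 5,9-diol; 1R,2S,3S,4S,5R,9S,14R; 7E,11E), via kinetic allylborane 27 (not isolated), via equilibrated allylborane 28 (not isolated), via allylboronate aldehyde 29 (not isolated), via macrocyclic boron alkoxide 30 (not isolated)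
Conditions: 26 (0.95 equiv), 24 (1.0 equiv), toluene, 0 °C, then 85 °C; cool to −78 °C and add to 21 (0.02 M in toluene), −78 °C; dilute to 0.002 M, 23 to 50 °C; pH 7 phosphate buffer, 30% H2O2, THF/MeOH, 0 °C
Reagents that add atoms: none
Why: Proposed new method: 26 hydroborates the CH2=C bond of allene 24 to give 27, which equilibrates on heating by 1,3-boratropic shifts to 28 (Bpin trans to CH2B(Ipc)2), a three-carbon unit with a fast allylborane end and a slow allylboronate end. The closest known reaction types are the intermolecular allene hydroboration–double allylboration, which joins two separate aldehydes to (E)-2-methyl-1,5-anti-pent-2-ene-1,5-diols, and the tandem double allylation of 1,4- and 1,5-dicarbonyl compounds by bis-boron reagents, which closes five- and six-membered rings; new here is that the two aldehydes are the ends of one 11-carbon chain, so that the second allylation closes ring A. At −78 °C only the allylborane end reacts: a chair Zimmerman–Traxler transition state forms C8–C9, the Ipc groups direct C8 to the Re face of the C9 aldehyde (9S), and the alkene geometry of 28 fixes the transient boron-bearing centre C8 of 29 with Bpin anti to O9. On dilution and warming the tertiary allylboronate of 29 attacks the C5 aldehyde through its CH2 terminus C6 in an intramolecular SE2′ allylboration, so that ring A is closed in a [11+3] mode as a 14-membered ring that shares C5–C8 with a six-membered chair. With the C9 chain equatorial and the C8 methyl group axial in that chair, the new C7=C8 bond is E and the chirality of C8 is transferred to C5 (5R, 1,5-anti to C9), so both new stereocentres go back to the one chiral reagent 26 and not to the bias of the epoxy aldehyde. Site selectivity between the aldehydes is needed and is secured by the substrate: the hindered γ,γ-disubstituted end of 28 should meet the CH2-flanked C9 aldehyde much faster than the C5 aldehyde on the quaternary C4, whereas the unhindered C6 terminus of 29 can still reach that hindered but inductively activated aldehyde. Allylboron reagents add to aldehydes only, so lactone, acrylate, acetate and epoxide are spectators, and the rate gap between the two boron ends allows high dilution to be applied to the ring closure alone. Buffered H2O2 then cleaves the B–O and B–C bonds of 30 without base.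

Step 19
Reactants: 31 5-O-deacetylmichaolide A
Product: 32 9-O-triethylsilyl-5-O-deacetylmichaolide A
Conditions: TESCl (1.1 equiv), imidazole, CH2Cl2, −20 °C
Reagents that add atoms: triethylsilyl chloride, CC[Si](Cl)(CC)CC
Why: Kinetic silylation should take the allylic C9 hydroxyl, flanked by a planar sp2 carbon, in preference to the C5 hydroxyl, which sits next to the fully substituted epoxide carbon C4.

Step 20
Reactants: 32 9-O-triethylsilyl-5-O-deacetylmichaolide A
Product: 33 9-O-triethylsilylmichaolide A
Conditions: Ac2O, DMAP, pyridine, CH2Cl2, 0 °C to rt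
Reagents that add atoms: acetic anhydride, CC(=O)OC(C)=O
Why: DMAP-catalysed acetylation of the remaining hindered secondary alcohol; no other nucleophilic site is left.

Step 21
Reactants: 33 9-O-triethylsilylmichaolide A
Product: 34 michaolide A
Conditions: HF·pyridine, pyridine, THF, 0 °C
Reagents that add atoms: none
Why: A secondary allylic TES ether is cleaved by buffered HF under conditions that should spare the acetates, the acrylate and the epoxide, which is deactivated by its two neighbouring C–O bonds; no alkoxide is formed, so the oxy-Cope channel stays closed.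

## Compound list

1 | 4-methylpent-3-en-1-ol | CC(C)=CCCO | starting material
2 | tert-butyl(dimethyl)[(4-methylpent-3-en-1-yl)oxy]silane | CC(C)=CCCO[Si](C)(C)C(C)(C)C | intermediate
3 | (E)-5-(tert-butyldimethylsilyloxy)-2-methylpent-2-en-1-ol | OC/C(C)=C/CCO[Si](C)(C)C(C)(C)C | intermediate
4 | (E)-[(5-bromo-4-methylpent-3-en-1-yl)oxy](tert-butyl)dimethylsilane | BrC/C(C)=C/CCO[Si](C)(C)C(C)(C)C | intermediate
5 | (E)-tert-butyl(dimethyl)[(4-methylhept-3-en-6-yn-1-yl)oxy]silane | C#CC/C(C)=C/CCO[Si](C)(C)C(C)(C)C | intermediate
6 | tert-butyl(dimethyl)(prop-2-yn-1-yloxy)silane | C#CCO[Si](C)(C)C(C)(C)C | starting material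
7 | (E)-[3-(tert-butyldimethylsilyloxy)-2-methylprop-1-enyl]dimethylalane | C[Al](C)/C=C(\C)CO[Si](C)(C)C(C)(C)C | intermediate
8 | lithium butyl(dimethyl)[(E)-3-(tert-butyldimethylsilyloxy)-2-methylprop-1-enyl]alanate | [Li+].CCCC[Al-](C)(C)/C=C(\C)CO[Si](C)(C)C(C)(C)C | intermediate
9 | (E)-4-(tert-butyldimethylsilyloxy)-3-methylbut-2-en-1-ol | OC/C=C(\C)CO[Si](C)(C)C(C)(C)C | intermediate
10 | (E)-4-(tert-butyldimethylsilyloxy)-3-methylbut-2-enal | O=C/C=C(\C)CO[Si](C)(C)C(C)(C)C | intermediate
11 | (1E,4E)-dienyl(dicyclohexyl)borane from 5 | CC(C)(C)[Si](C)(C)OCC/C=C(\C)C/C=C/B(C1CCCCC1)C1CCCCC1 | intermediate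
12 | (1E,4E)-dienyl(methyl)zinc from 11 | CC(C)(C)[Si](C)(C)OCC/C=C(\C)C/C=C/[Zn]C | intermediate
13 | (2E,4S,5E,8E)-1,11-bis(tert-butyldimethylsilyloxy)-2,8-dimethylundeca-2,5,8-trien-4-ol | CC(C)(C)[Si](C)(C)OCC/C=C(\C)C/C=C/[C@H](O)/C=C(\C)CO[Si](C)(C)C(C)(C)C | intermediate
14 | (4R,5R,6R)-5,6-epoxide of 13 (C1–C14 epoxide, erythro to C2–OH) | CC(C)(C)[Si](C)(C)OCC/C=C(\C)C[C@H]1O[C@@H]1[C@H](O)/C=C(\C)CO[Si](C)(C)C(C)(C)C | intermediate
15 | 2-(diethoxyphosphoryl)acetate of 14 | CC(C)(C)[Si](C)(C)OCC/C=C(\C)C[C@H]1O[C@@H]1[C@H](OC(=O)CP(=O)(OCC)OCC)/C=C(\C)CO[Si](C)(C)C(C)(C)C | intermediate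
16 | α-(diethoxyphosphoryl)-γ-butyrolactone with free C14–OH (present as its potassium carbanion; C15 not defined) | CCOP(=O)(OCC)C1C(=O)O[C@H](/C=C(\C)CO[Si](C)(C)C(C)(C)C)[C@H]1[C@H](O)C/C(C)=C/CCO[Si](C)(C)C(C)(C)C | intermediate
17 | (1R,2R,14R)-α-methylene-γ-butyrolactone alcohol | C=C1C(=O)O[C@H](/C=C(\C)CO[Si](C)(C)C(C)(C)C)[C@H]1[C@H](O)C/C(C)=C/CCO[Si](C)(C)C(C)(C)C | intermediate
18 | C14 acetate of 17 | C=C1C(=O)O[C@H](/C=C(\C)CO[Si](C)(C)C(C)(C)C)[C@H]1[C@H](OC(C)=O)C/C(C)=C/CCO[Si](C)(C)C(C)(C)C | intermediate
19 | (1R,2R,14R)-C5,C9-diol | C=C1C(=O)O[C@H](/C=C(\C)CO)[C@H]1[C@H](OC(C)=O)C/C(C)=C/CCO | intermediate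
20 | (1R,2S,3S,4S,14R)-3,4-epoxy C5,C9-diol | C=C1C(=O)O[C@H]([C@@H]2O[C@@]2(C)CO)[C@H]1[C@H](OC(C)=O)C/C(C)=C/CCO | intermediate
21 | (1R,2S,3S,4R,14R)-C5,C9-dialdehyde | C=C1C(=O)O[C@H]([C@@H]2O[C@@]2(C)C=O)[C@H]1[C@H](OC(C)=O)C/C(C)=C/CC=O | intermediate
22 | but-2-yn-1-ol | CC#CCO | starting material
23 | but-2-yn-1-yl methyl carbonate | CC#CCOC(=O)OC | intermediate
24 | 2-(buta-2,3-dien-2-yl)-4,4,5,5-tetramethyl-1,3,2-dioxaborolane | C=C=C(C)B1OC(C)(C)C(C)(C)O1 | intermediate
25 | (1S,5S)-(−)-α-pinene | CC1=CC[C@H]2C[C@@H]1C2(C)C | starting material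
26 | (+)-diisopinocampheylborane, (lIpc)2BH | B([C@H]1C[C@H]2C[C@@H]([C@@H]1C)C2(C)C)[C@H]1C[C@H]2C[C@@H]([C@@H]1C)C2(C)C | intermediate
27 | γ-boryl allylborane, boron groups cis (kinetic) | B(C/C=C(/C)B1OC(C)(C)C(C)(C)O1)([C@H]1C[C@H]2C[C@@H]([C@@H]1C)C2(C)C)[C@H]1C[C@H]2C[C@@H]([C@@H]1C)C2(C)C | intermediate
28 | γ-boryl allylborane, boron groups trans (equilibrated) | B(C/C=C(\C)B1OC(C)(C)C(C)(C)O1)([C@H]1C[C@H]2C[C@@H]([C@@H]1C)C2(C)C)[C@H]1C[C@H]2C[C@@H]([C@@H]1C)C2(C)C | intermediate
29 | C9 borinate / C8 tertiary allylboronate with free C5 aldehyde | C=C1C(=O)O[C@H]([C@@H]2O[C@@]2(C)C=O)[C@H]1[C@H](OC(C)=O)C/C(C)=C/C[C@H](OB([C@H]3C[C@H]4C[C@@H]([C@@H]3C)C4(C)C)[C@H]3C[C@H]4C[C@@H]([C@@H]3C)C4(C)C)[C@@](C)(C=C)B3OC(C)(C)C(C)(C)O3 | intermediate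
30 | macrocyclic C9 borinate / C5 pinacol borate | C=C1C(=O)O[C@H]2[C@H]1[C@H](OC(C)=O)C/C(C)=C/C[C@H](OB([C@H]3C[C@H]4C[C@@H]([C@@H]3C)C4(C)C)[C@H]3C[C@H]4C[C@@H]([C@@H]3C)C4(C)C)/C(C)=C/C[C@@H](OB3OC(C)(C)C(C)(C)O3)[C@]1(C)O[C@@H]21 | intermediate
31 | 5-O-deacetylmichaolide A | C=C1C(=O)O[C@H]2[C@H]1[C@H](OC(C)=O)C/C(C)=C/C[C@H](O)/C(C)=C/C[C@@H](O)[C@]1(C)O[C@@H]21 | intermediate
32 | 9-O-triethylsilyl-5-O-deacetylmichaolide A | C=C1C(=O)O[C@H]2[C@H]1[C@H](OC(C)=O)C/C(C)=C/C[C@H](O[Si](CC)(CC)CC)/C(C)=C/C[C@@H](O)[C@]1(C)O[C@@H]21 | intermediate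
33 | 9-O-triethylsilylmichaolide A | C=C1C(=O)O[C@H]2[C@H]1[C@H](OC(C)=O)C/C(C)=C/C[C@H](O[Si](CC)(CC)CC)/C(C)=C/C[C@@H](OC(C)=O)[C@]1(C)O[C@@H]21 | intermediate
34 | michaolide A | C=C1C(=O)O[C@H]2[C@H]1[C@H](OC(C)=O)C/C(C)=C/C[C@H](O)/C(C)=C/C[C@@H](OC(C)=O)[C@]1(C)O[C@@H]21 | target

## Step count and least certain steps

Total step count: 21. Longest linear sequence: 16 steps (steps 1–4, 7–14, 18–21).

**Step 18 (key step, proposed new method).**
- Most likely failure: the ring closure is slow. The allylboronate end reacts sluggishly even between separate molecules, so at high dilution intermolecular allylboration (oligomerisation) or decay of the C9-derived chain may compete.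
- Next: loss of site selectivity if 28 also attacks the activated C5 aldehyde.
- Also: erosion of the E/Z and facial outcome if the chair demanded by C8 is mismatched with the intrinsic bias of the epoxy aldehyde or with the tether.
- Fallback (known chemistry, from 20 back to 33). The less hindered C9 hydroxyl of 20 is silylated (TBSCl, imidazole) to the mono-silyl ether F1, and Dess–Martin oxidation gives the epoxy aldehyde F2. Allenylboronate 24 is then used as a propargylating agent under a chiral BINOL-derived phosphoric acid (TRIP, the enantiomer that serves the 5R face). It adds through its CH2 terminus to give the homopropargylic alcohol F3. Acetylation gives the acetate F4, HF·pyridine the primary alcohol F5, and Dess–Martin oxidation the ynal F6. A reductive alkyne–aldehyde macrocyclisation with zerovalent nickel (Ni(cod)2, IMes·HCl, KOtBu, Et3SiH) forms C8–C9 at the methyl-bearing alkyne carbon. This creates the E-alkene and delivers the C9 oxygen directly as its triethylsilyl ether, which is 33.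

**Step 10 (proposed new method).**
- Most likely failure: attack of the liberated C14 alkoxide on phosphorus, followed by phosphate transfer and three-membered ring closure. This is the cyclopropanation channel of phosphonoacetate/epoxide chemistry.
- Alternatively: epoxide opening so slow that acyl transfer and decomposition of the allylic ester take over.
- Fallback (known chemistry, from 14 back to 17). The free epoxy alcohol 14 is treated with a lithium alkynyl(trimethyl)aluminate made from Me3SiC≡CLi and Me3Al. Such ate complexes substitute 2,3-epoxy alcohols at the carbon next to the carbinol with inversion, which gives the silylalkynyl 1,3-diol F7. K2CO3/MeOH gives the terminal alkyne diol F8. Cyclocarbonylation of the homopropargylic alcohol with divalent palladium (PdCl2, SnCl2, PPh3, CO, MeCN) builds the α-methylene lactone. Any lactone closed on O14 (cis-disubstituted) is equilibrated to the trans lactone on O2, which is 17.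

**Step 8.**
- Most likely failure: competing epoxidation of the more electron-rich C3=C4 alkene through the same C2 hydroxyl, or over-oxidation of 14. The choice between two allylic alkenes rests on catalyst matching alone.
- Fallback (from 5 and 6 back to 14; it also replaces step 7). Lithiation of 5 and trapping with paraformaldehyde give the propargylic alcohol F9. NaAlH2(OCH2CH2OMe)2 reduces it to the (E)-allylic alcohol F10. Sharpless epoxidation of this primary alcohol, which has only one allylic alkene, with D-(−)-DET gives the epoxy alcohol F11. Dess–Martin oxidation gives the epoxy aldehyde F12. The alkenylalane 7 from step 5, used as its alanate 8, adds to F12 anti to the epoxide C–O bond (Cornforth or polar Felkin–Anh control) to give the erythro epoxy alcohol 14.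

**Step 19.**
- Most likely failure: poor site selectivity in the silylation, because both hydroxyl groups are secondary and the ring conformation may shield C9.
- Fallback (from 31 back to 34, same step count). MnO2 oxidises only the allylic C9 hydroxyl to the enone F13. Acetylation of the remaining C5 hydroxyl gives the acetoxy enone F14. 1,2-Reduction with (R)-Me-CBS and catecholborane, in which the α-methylalkenyl group acts as the large substituent, resets 9S and gives 34.

## Further compounds

F1 | step 18 | C9 mono-TBS ether of 20 | C=C1C(=O)O[C@H]([C@@H]2O[C@@]2(C)CO)[C@H]1[C@H](OC(C)=O)C/C(C)=C/CCO[Si](C)(C)C(C)(C)C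
F2 | step 18 | C5 epoxy aldehyde, C9 TBS ether | C=C1C(=O)O[C@H]([C@@H]2O[C@@]2(C)C=O)[C@H]1[C@H](OC(C)=O)C/C(C)=C/CCO[Si](C)(C)C(C)(C)C
F3 | step 18 | (5R)-homopropargylic alcohol (C7≡C8–CH3), C9 TBS ether | C=C1C(=O)O[C@H]([C@@H]2O[C@@]2(C)[C@@H](CC#CC)O)[C@H]1[C@H](OC(C)=O)C/C(C)=C/CCO[Si](C)(C)C(C)(C)C
F4 | step 18 | C5 acetate of F3 | C=C1C(=O)O[C@H]([C@@H]2O[C@@]2(C)[C@@H](CC#CC)OC(C)=O)[C@H]1[C@H](OC(C)=O)C/C(C)=C/CCO[Si](C)(C)C(C)(C)C
F5 | step 18 | C9 primary alcohol from F4 | C=C1C(=O)O[C@H]([C@@H]2O[C@@]2(C)[C@@H](CC#CC)OC(C)=O)[C@H]1[C@H](OC(C)=O)C/C(C)=C/CCO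
F6 | step 18 | ynal (C9 aldehyde, C7≡C8–CH3) | C=C1C(=O)O[C@H]([C@@H]2O[C@@]2(C)[C@@H](CC#CC)OC(C)=O)[C@H]1[C@H](OC(C)=O)C/C(C)=C/CC=O
F7 | step 10 | C1-(trimethylsilylethynyl) C2,C14-diol | C[Si](C)(C)C#C[C@@H]([C@H](O)/C=C(\C)CO[Si](C)(C)C(C)(C)C)[C@H](O)C/C(C)=C/CCO[Si](C)(C)C(C)(C)C
F8 | step 10 | C1-ethynyl C2,C14-diol | C#C[C@@H]([C@H](O)/C=C(\C)CO[Si](C)(C)C(C)(C)C)[C@H](O)C/C(C)=C/CCO[Si](C)(C)C(C)(C)C
F9 | step 8 | (E)-8-(tert-butyldimethylsilyloxy)-5-methyloct-5-en-2-yn-1-ol | OCC#CC/C(C)=C/CCO[Si](C)(C)C(C)(C)C
F10 | step 8 | (2E,5E)-8-(tert-butyldimethylsilyloxy)-5-methylocta-2,5-dien-1-ol | OC/C=C/C/C(C)=C/CCO[Si](C)(C)C(C)(C)C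
F11 | step 8 | (2R,3R)-2,3-epoxide of F10 | OC[C@H]1O[C@@H]1C/C(C)=C/CCO[Si](C)(C)C(C)(C)C
F12 | step 8 | epoxy aldehyde from F11 | O=C[C@H]1O[C@@H]1C/C(C)=C/CCO[Si](C)(C)C(C)(C)C
F13 | step 19 | 9-oxo-5-O-deacetylmichaolide A | C=C1C(=O)O[C@H]2[C@H]1[C@H](OC(C)=O)C/C(C)=C/CC(=O)/C(C)=C/C[C@@H](O)[C@]1(C)O[C@@H]21
F14 | step 19 | 9-oxomichaolide A | C=C1C(=O)O[C@H]2[C@H]1[C@H](OC(C)=O)C/C(C)=C/CC(=O)/C(C)=C/C[C@@H](OC(C)=O)[C@]1(C)O[C@@H]21
A1 | alternative 1 | methyl (Z)-2-(bromomethyl)enoate with terminal C2 epoxy aldehyde (open at C1–C2) | COC(=O)/C(CBr)=C/[C@H](OC(C)=O)C/C(C)=C/C[C@H](O[Si](CC)(CC)CC)/C(C)=C/C[C@@H](OC(C)=O)[C@]1(C)O[C@H]1C=O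
A2 | alternative 2 | methyl-capped diyne (open at C7/C8) | C=C1C(=O)O[C@H]([C@@H]2O[C@@]2(C)[C@@H](CC#CC)OC(C)=O)[C@H]1[C@H](OC(C)=O)C/C(C)=C/C[C@H](O)C#CC
A3 | alternative 2 | 14-membered cycloalkyne (C7≡C8) | C=C1C(=O)O[C@H]2[C@H]1[C@H](OC(C)=O)C/C(C)=C/C[C@H](O)C#CC[C@@H](OC(C)=O)[C@]1(C)O[C@@H]21
A4 | alternative 3 | 9-deoxymichaolide A | C=C1C(=O)O[C@H]2[C@H]1[C@H](OC(C)=O)C/C(C)=C/CC/C(C)=C/C[C@@H](OC(C)=O)[C@]1(C)O[C@@H]21
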